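Neither flask can hold more target than the substrate charged, yet the last rise of the readings, carried on straight, puts east at 145% after 80 min. That is one extreme, and it is impossible. The other extreme stops dead at the last reading.

| flask | substrate | remark | time |
|---|---|---|---|
| Thursday's | 0.35 M | run made earlier |  |
| Saturday's | 0.70 M | run made earlier |  |
| east | 0.50 M |  | 80 min |
| north | 0.25 M |  | 40 min |

- Thursday's (time / min: target / %): 3.00: 1.8; 6.00: 12.2; 10.0: 27.9; 12.0: 33.0; 15.0: 40.1; 20.0: 49.6
- Saturday's (time / min: target / %): 3.00: 2.5; 6.00: 11.8; 10.0: 26.5; 12.0: 32.7; 15.0: 41.2; 20.0: 47.7

(scatter of a reading: 1 percentage point)

* which one finishes higher in amount of target, in percent of the substrate charged ("neither" within 2 percentage points) (east / north / neither)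
* amount of target at the end, in percent of the substrate charged, east
* amount of target at the end, in percent of the substrate charged, north

- the earlier runs were read with a standard deviation of 1 percentage point

The real flask lies between these extremes, and the runs show how far. Their charges stand twice apart, yet they agree within the scatter, so I drop the charge and average them: 27.2%, 40.6% and 48.7% at 10.0 min, 15.0 min and 20.0 min. The rise over equal steps falls from 13 points to 8 points. I therefore count in h, the half-life of the remaining rise, which is 6.67 min. Summing the shrinking steps gives a rough plateau of 60.4%, if the rise goes on shrinking by the same factor.

After the last reading, north has 3.00 half-lives and east 8.99. My reckoning gives 58.9% for north and 60.4% for east, a gap smaller than the margin, so I answer neither.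

The forecast chooses north, with 28% for east and 50% for north: “I lean towards consumption of target, so north, with wide ranges.”

The flasks give 58.1% in east and 57.6% in north, so the answer is neither.

    substrate → intermediate A (k = 0.00690 s⁻¹)
    intermediate A → intermediate B (k = 0.00250 s⁻¹)
    intermediate B → target (k = 0.00390 s⁻¹)
    target ⇌ isomer of the product (K = 0.720, k = 0.00750 s⁻¹)

East holds 58.1% target and 41.9% isomer of the product at 80.0 min, and the same at 800 min. Their ratio is the equilibrium constant 0.72, which is thermodynamic control. Now take north read at 15 min. North's gap below its end value is 8.9 points at 20.0 min. Going back 0.750 of my half-lives, that gap grows to 15 points, which puts target at 42.6%. The flask read then holds 40.2% target.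

The data are simulated with made-up constants, and the scatter is random.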